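**Retrosynthetic overview**
- Target 11 (ring numbering C1=O, C2–nonadecyl, C3–H, C4=O, C5–H, C6–H) comes from 2-nonadecylcyclohex-2-ene-1,4-dione 9 by enolisation to the hydroquinone and oxidation.
- The strategy rests on the 1,4-relationship of the C1 and C4 carbonyls across the C5–C6 ring bond. This dissonant bond is made by oxidatively joining the two terminal CH2 carbons of the Z bis(silyl enol ether) 8, which closes the only ring, the six-membered carbocycle.
- 8 comes from double enol silylation of the cis-enedione 7, and 7 from peracid opening of 2,5-dimethyl-3-nonadecylfuran 6. The furan ring carbons become C1–C4 with the cis C2=C3 alkene, and its two methyl groups become C5 and C6.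
- 6 comes from Friedel–Crafts acylation of 2,5-dimethylfuran 3 with nonadecanoyl chloride 2 (from acid 1), then Wolff–Kishner reduction.

Key step: step 6

Remark: the target has no stereocentre and is achiral, so no enantiomer has to be controlled; the only stereochemical element of the route is the Z alkene of 7 and 8.

Step 1
Reactants: 1 nonadecanoic acid
Product: 2 nonadecanoyl chloride
Conditions: (COCl)2, DMF (cat.), CH2Cl2, 0 °C to rt; used crude
Reagents that add atoms: oxalyl chloride, O=C(Cl)C(=O)Cl
Why: Acyl chloride formation through the DMF-derived chloroiminium catalyst is general for saturated fatty acids and gives only gaseous by-products.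

Step 2
Reactants: 2 nonadecanoyl chloride; 3 2,5-dimethylfuran
Product: 4 1-(2,5-dimethylfuran-3-yl)nonadecan-1-one
Conditions: SnCl4, CH2Cl2, −20 to 0 °C (furan added last)
Reagents that add atoms: none
Why: Friedel–Crafts acylation: with both α-positions blocked by methyl groups the acylium ion can only enter one of the two equivalent β-positions, the mild Lewis acid at low temperature spares the acid-sensitive furan, and the acyl group deactivates the ring against a second acylation.

Step 3
Reactants: 4 1-(2,5-dimethylfuran-3-yl)nonadecan-1-one
Product: 6 2,5-dimethyl-3-nonadecylfuran, via acylfuran hydrazone 5 (not isolated)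
Conditions: N2H4·H2O, KOH, diethylene glycol, 130 then 200 °C
Reagents that add atoms: none
Why: Wolff–Kishner reduction (Huang-Minlon procedure) takes the hetaryl ketone to the methylene group through its hydrazone, and the furan and the saturated chain are inert to hot alkali.

Step 4
Reactants: 6 2,5-dimethyl-3-nonadecylfuran
Product: 7 (3Z)-3-nonadecylhex-3-ene-2,5-dione
Conditions: mCPBA (1.0 equiv), NaHCO3, CH2Cl2, 0 °C, dark; no chromatography on acidic silica
Reagents that add atoms: 3-chloroperoxybenzoic acid (mCPBA), O=C(OO)c1cccc(Cl)c1
Why: Oxidative ring opening of a 2,5-dialkylfuran by a peracid (epoxidation of the electron-rich ring C=C, then collapse to the 1,4-enedione) should give the two acetyl groups cis because they are cis in the ring, and the buffered, cold, dark conditions keep the Z alkene from isomerising.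

Step 5
Reactants: 7 (3Z)-3-nonadecylhex-3-ene-2,5-dione
Product: 8 (3Z)-3-nonadecyl-2,5-bis(trimethylsilyloxy)hexa-1,3,5-triene
Conditions: TMSOTf (2.4 equiv), Et3N (3.5 equiv), CH2Cl2, −20 to 0 °C; cold NaHCO3 wash, used crude
Reagents that add atoms: trimethylsilyl trifluoromethanesulfonate, C[Si](C)(C)OS(=O)(=O)C(F)(F)F
Why: Soft enolisation (silyl triflate/tertiary amine enol silylation) turns each methyl ketone into its 2-siloxydiene by O-silylation and loss of a methyl proton, the only sp3 α-hydrogens present, and is chosen over amide bases because a metal enolate of a cis-enedione would close by intramolecular aldol addition to a 4-hydroxycyclopentenone; the C3=C4 bond is not touched, so its Z geometry passes into 8.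

Step 6
Reactants: 8 (3Z)-3-nonadecyl-2,5-bis(trimethylsilyloxy)hexa-1,3,5-triene
Product: 9 2-nonadecylcyclohex-2-ene-1,4-dione
Conditions: CAN (2.2 equiv), NaHCO3 (5 equiv), MeCN/CH2Cl2, −20 °C, slow addition of 8 (final ca. 0.005 M); crude product used directly
Reagents that add atoms: none
Why: Proposed new method: Ce(IV) should remove one electron from the electron-rich cross-conjugated bis(siloxy)triene; the radical cation, after loss of Me3Si+ an α-keto radical centred on one terminal CH2, attacks the CH2 terminus of the second silyl enol ether, and the resulting α-siloxy allylic radical is oxidised by a second Ce(IV) and desilylated to the second ketone. The closest known reaction type is the ceric ammonium nitrate or copper(II) oxidative coupling of silyl enol ethers to 1,4-diketones, including intramolecular cases with tethered bis-enol ethers and cyclisations of α-keto radicals onto enol ethers, but closure of a cyclohex-2-ene-1,4-dione from a 2,5-bis(siloxy)hexatriene has not been shown. The one ring closes 6-endo-trig, which should win over 5-exo attack at the siloxy-bearing carbon because the electrophilic radical adds to the nucleophilic, unsubstituted CH2 end and gives a stabilised radical. No stereocentre is formed. The step needs ring closure to beat dimerisation, hydrolysis of the enol ethers and reaction at other sites: the Z C=C bond inherited from the furan holds the two CH2 termini within bonding distance, the two equivalent ways of starting the oxidation lead to the same C5–C6 bond, and slow addition at high dilution under bicarbonate buffer suppresses the bimolecular and acid-driven paths. Enolisation and further oxidation of 9 in the flask would only move material toward 11.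

Step 7
Reactants: 9 2-nonadecylcyclohex-2-ene-1,4-dione
Product: 11 2-nonadecyl-1,4-benzoquinone, via 2-nonadecylhydroquinone 10 (not isolated)
Conditions: TsOH·H2O (cat.), CH2Cl2, rt, Ar; then Ag2O, MgSO4, Et2O, rt
Reagents that add atoms: none
Why: Acid-catalysed double enolisation of the cyclohex-2-ene-1,4-dione is driven by aromatisation to the hydroquinone, and silver(I) oxide oxidation of a hydroquinone to the 1,4-benzoquinone is a standard transformation that a saturated alkyl chain tolerates.

**Compound list**
1 | nonadecanoic acid | CCCCCCCCCCCCCCCCCCC(=O)O | starting material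
2 | nonadecanoyl chloride | CCCCCCCCCCCCCCCCCCC(=O)Cl | intermediate
3 | 2,5-dimethylfuran | Cc1ccc(C)o1 | starting material
4 | 1-(2,5-dimethylfuran-3-yl)nonadecan-1-one | CCCCCCCCCCCCCCCCCCC(=O)c1cc(C)oc1C | intermediate
5 | 1-(2,5-dimethylfuran-3-yl)nonadecan-1-one hydrazone (C=N isomers) | CCCCCCCCCCCCCCCCCCC(=NN)c1cc(C)oc1C | intermediate
6 | 2,5-dimethyl-3-nonadecylfuran | CCCCCCCCCCCCCCCCCCCc1cc(C)oc1C | intermediate
7 | (3Z)-3-nonadecylhex-3-ene-2,5-dione | CC(=O)/C=C(CCCCCCCCCCCCCCCCCCC)\C(C)=O | intermediate
8 | (3Z)-3-nonadecyl-2,5-bis(trimethylsilyloxy)hexa-1,3,5-triene | C=C(O[Si](C)(C)C)/C=C(CCCCCCCCCCCCCCCCCCC)\C(=C)O[Si](C)(C)C | intermediate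
9 | 2-nonadecylcyclohex-2-ene-1,4-dione | O=C1CCC(=O)C(CCCCCCCCCCCCCCCCCCC)=C1 | intermediate
10 | 2-nonadecylbenzene-1,4-diol (2-nonadecylhydroquinone) | Oc1ccc(O)c(CCCCCCCCCCCCCCCCCCC)c1 | intermediate
11 | 2-nonadecylcyclohexa-2,5-diene-1,4-dione (2-nonadecyl-1,4-benzoquinone) | CCCCCCCCCCCCCCCCCCCC1=CC(=O)C=CC1=O | target

**Totals**
Total step count: 7. Longest linear sequence: 7 steps, from nonadecanoic acid 1.

**Steps most likely to fail**

Step 6 (proposed new method). The radical cation may couple intermolecularly or oligomerise faster than it closes the ring. The enol ethers may be protodesilylated back to 7, the central double bond may rotate at the radical-cation stage and lose the cis arrangement, or nitrate may trap the radical. The fallback uses known chemistry and sets out from 8. Heating 8 in degassed toluene at 110–140 °C in base-washed glass should bring about the thermal disrotatory 6π-electrocyclisation of the Z-hexatriene. This forms the same C5–C6 bond one oxidation level lower and gives 2-nonadecyl-1,4-bis(trimethylsilyloxy)cyclohexa-1,3-diene F1. Dehydrogenation with DDQ in benzene at room temperature should give 2-nonadecyl-1,4-bis(trimethylsilyloxy)benzene F2. Acid-catalysed methanolysis of the aryl silyl ethers (MeOH, catalytic citric acid, argon) returns to the route at hydroquinone 10, which the silver oxide stage of step 7 takes to 11.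

Step 5. The silyl triflate or the amine may isomerise the Z alkene by reversible activation or conjugate addition. The mono-silylated intermediate may close onto the second ketone in an aldol-type reaction to a cyclopentenone, enolisation may run toward the chain CH2 (vinylogous position), or the bis(enol ether) may hydrolyse on work-up. The fallback leaves the enedione line and sets out from 2. Friedel–Crafts acylation of 1,4-dimethoxybenzene with 2 (AlCl3, CH2Cl2, 0 °C) should give 1-(2,5-dimethoxyphenyl)nonadecan-1-one F3. Ionic hydrogenation of the aryl ketone (Et3SiH, CF3CO2H) should give 1,4-dimethoxy-2-nonadecylbenzene F4. Oxidative demethylation with ceric ammonium nitrate in MeCN/H2O at 0 °C comes back to the route at 11.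

Step 4. The 3-chlorobenzoic acid by-product or light may isomerise the cis-enedione to the trans isomer, or the peracid may over-oxidise the ring-opening intermediate (Baeyer–Villiger-type). The fallback sets out from 6. Dye-sensitised photooxygenation (O2, tetraphenylporphyrin, visible light, CH2Cl2, −78 °C) adds singlet oxygen across the furan in a [4+2] sense to give the racemic endoperoxide 1,4-dimethyl-5-nonadecyl-2,3,7-trioxabicyclo[2.2.1]hept-5-ene F5. Reduction with dimethyl sulfide at −78 to 0 °C in the dark, without acid, comes back to the route at 7.

**Further compounds**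
F1 | step 6 | 2-nonadecyl-1,4-bis(trimethylsilyloxy)cyclohexa-1,3-diene | C[Si](C)(C)OC1=CC(CCCCCCCCCCCCCCCCCCC)=C(O[Si](C)(C)C)CC1
F2 | step 6 | 2-nonadecyl-1,4-bis(trimethylsilyloxy)benzene | C[Si](C)(C)Oc1ccc(O[Si](C)(C)C)c(CCCCCCCCCCCCCCCCCCC)c1
F3 | step 5 | 1-(2,5-dimethoxyphenyl)nonadecan-1-one | CCCCCCCCCCCCCCCCCCC(=O)c1cc(OC)ccc1OC
F4 | step 5 | 1,4-dimethoxy-2-nonadecylbenzene | CCCCCCCCCCCCCCCCCCCc1cc(OC)ccc1OC
F5 | step 4 | 1,4-dimethyl-5-nonadecyl-2,3,7-trioxabicyclo[2.2.1]hept-5-ene (racemic) | CC12OOC(C)(O1)C=C2CCCCCCCCCCCCCCCCCCC
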